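The route disconnects pyran ring C at C4a–C4 and O1–C2, back to a 1,1-dimethylpropargyl ether on the ring B oxygen that lies para to the bridge carbon C6. In one thermal operation a Claisen shift, enolisation, 1,5-hydrogen shift and oxa-6π closure turn this ether into the 2,2-dimethyl-2H-chromene. The step exploits the position of O1 on C8a, para to C6: ring B is mirror-symmetric about the C6–C8a axis, so both ortho carbons are identical. The C5 and C7 oxygens are silylated so that only O1 can close. The precursor is isobutyrylfilicinic acid (ring A) joined by CH2 to this symmetric aryl propargyl ether.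

Key step: step 6

Remark on the chemistry: a free hydroxyl on C5 would sit next to the allene that the Claisen shift places on C4a and could take over the hydrogen shift and ring closure, giving the isomeric chromene with the ring oxygen ortho to the bridge. The C5 and C7 oxygens are therefore carried as silyl ethers from the aldehyde stage until after the key step, which leaves the skeletons of precursor and product unchanged.

Abbreviation: TBS = tert-butyldimethylsilyl. Ring A is drawn throughout as the enol tautomer of the target SMILES. The target has no stereocentre.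

Step 1
Reactants: 1 phloroglucinol; 2 isobutyryl chloride
Product: 3 2-methyl-1-(2,4,6-trihydroxyphenyl)propan-1-one (phlorisobutyrophenone)
Conditions: AlCl3 (3 equiv), PhNO2/CH2Cl2, 0 °C to 40 °C; then ice/1 M HCl
Reagents that add atoms: none
Why: Friedel–Crafts C-acylation of a highly activated, threefold-symmetric arene; the first acyl group deactivates the ring, so the reaction should stop at the monoketone.

Step 2
Reactants: 3 2-methyl-1-(2,4,6-trihydroxyphenyl)propan-1-one
Product: 5 isobutyrylfilicinic acid [3,5-dihydroxy-6,6-dimethyl-2-(2-methylpropanoyl)cyclohexa-2,4-dien-1-one], via monomethyl ketone 4 (not isolated)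
Conditions: NaOMe (3 equiv), MeI (2.2 equiv), MeOH, 0 °C to rt; then 1 M HCl
Reagents that add atoms: iodomethane, CI
Why: Base-mediated dearomative C-methylation of an acylphloroglucinol, in which the phenoxide is alkylated at a ring carbon and the second methyl group is known to favour the already methylated carbon of 4, giving the gem-dimethyl cyclohexadienone with one ring CH left free for the coupling.

Step 3
Reactants: 6 2,4,6-trihydroxybenzaldehyde; 7 3-chloro-3-methylbut-1-yne
Product: 8 2,6-dihydroxy-4-[(2-methylbut-3-yn-2-yl)oxy]benzaldehyde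
Conditions: CuCl2·2H2O (1 mol %), DBU (1.3 equiv), 7 (1.1 equiv), MeCN, 0 °C to rt
Reagents that add atoms: none
Why: Copper-catalysed propargylic O-alkylation of a phenol; the 4-hydroxyl, para to the formyl group, is the most acidic and the only one not held in a hydrogen bond to the carbonyl, so one equivalent of 7 should etherify it alone.

Step 4
Reactants: 8 2,6-dihydroxy-4-[(2-methylbut-3-yn-2-yl)oxy]benzaldehyde
Product: 9 2,6-bis(TBS-oxy)-4-[(2-methylbut-3-yn-2-yl)oxy]benzaldehyde
Conditions: TBSCl (2.6 equiv), imidazole (5 equiv), DMF, rt to 40 °C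
Reagents that add atoms: tert-butyldimethylsilyl chloride, CC(C)(C)[Si](C)(C)Cl
Why: Imidazole-promoted O-silylation of phenols; excess reagent and gentle warming overcome the hydrogen bonds to the formyl group, while the terminal alkyne and the tertiary propargylic ether are inert.

Step 5
Reactants: 9 2,6-bis(TBS-oxy)-4-[(2-methylbut-3-yn-2-yl)oxy]benzaldehyde; 5 isobutyrylfilicinic acid
Product: 11 4-{2,6-bis(TBS-oxy)-4-[(2-methylbut-3-yn-2-yl)oxy]benzyl}-3,5-dihydroxy-6,6-dimethyl-2-(2-methylpropanoyl)cyclohexa-2,4-dien-1-one, via Knoevenagel adduct 10 (not isolated)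
Conditions: L-proline (20 mol %), Hantzsch ester (diethyl 2,6-dimethyl-1,4-dihydropyridine-3,5-dicarboxylate, 1.2 equiv), CH2Cl2, rt, dark
Reagents that add atoms: none
Why: Organocatalytic three-component reductive alkylation: proline-mediated Knoevenagel condensation at the only unsubstituted ring carbon of triketone 5 gives alkylidene 10, whose doubly activated C=C bond should take up hydride from the Hantzsch ester (transfer hydrogenation) before a second molecule of 5 can add, and neither the alkyne nor the silyl ethers react.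

Step 6
Reactants: 11 4-{2,6-bis(TBS-oxy)-4-[(2-methylbut-3-yn-2-yl)oxy]benzyl}-3,5-dihydroxy-6,6-dimethyl-2-(2-methylpropanoyl)cyclohexa-2,4-dien-1-one
Product: 15 4-{[5,7-bis(TBS-oxy)-2,2-dimethyl-2H-chromen-6-yl]methyl}-3,5-dihydroxy-6,6-dimethyl-2-(2-methylpropanoyl)cyclohexa-2,4-dien-1-one, via allenyl dienone 12 (not isolated), via allenyl phenol 13 (not isolated), via quinone methide 14 (not isolated)
Conditions: degassed o-xylene (0.02 M), 140 °C, sealed tube, argon
Reagents that add atoms: none
Why: Heating triggers an aryl propargyl Claisen [3,3] shift that joins the alkyne terminus to C4a and cuts the O–CMe2 bond, giving allenyl dienone 12, which enolises to allenyl phenol 13; a 1,5-hydrogen shift from the newly freed C8a hydroxyl to the central allene carbon gives o-quinone methide 14, which then cyclises. The closest known reaction type is the thermal rearrangement of aryl 1,1-dimethylpropargyl ethers to 2,2-dimethyl-2H-chromenes. Ring C, the six-membered pyran, is closed by a thermally allowed disrotatory oxa-6π electrocyclisation of 14 that remakes O1–C2 at the gem-dimethyl carbon. No stereocentre results, since C2 carries two methyl groups and the sp3 carbon of 12 is re-aromatised. The step needs the chromene and not a benzofuran, which neutral heating without base or metal secures by keeping the allene on the pericyclic path; the mirror symmetry of ring B about the C6–C8a axis removes any choice between the ortho carbons; and the silyl ethers on the C5 and C7 oxygens leave the C8a hydroxyl as the only one able to give up hydrogen, so closure can occur only onto O1.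

Step 7
Reactants: 15 4-{[5,7-bis(TBS-oxy)-2,2-dimethyl-2H-chromen-6-yl]methyl}-3,5-dihydroxy-6,6-dimethyl-2-(2-methylpropanoyl)cyclohexa-2,4-dien-1-one
Product: 16 4-[(5,7-dihydroxy-2,2-dimethyl-2H-chromen-6-yl)methyl]-3,5-dihydroxy-6,6-dimethyl-2-(2-methylpropanoyl)cyclohexa-2,4-dien-1-one (uliginosin B without the ring B isobutyryl group)
Conditions: KHF2 (5 equiv), MeOH, rt
Reagents that add atoms: none
Why: Fluoride-induced cleavage of aryl silyl ethers under weakly acidic conditions, which should free the two phenols without forming the phenoxide that could trigger retro-Michael scrambling at the bridge and without touching the chromene double bond.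

Step 8
Reactants: 16 4-[(5,7-dihydroxy-2,2-dimethyl-2H-chromen-6-yl)methyl]-3,5-dihydroxy-6,6-dimethyl-2-(2-methylpropanoyl)cyclohexa-2,4-dien-1-one; 2 isobutyryl chloride
Product: 17 uliginosin B
Conditions: TiCl4 (3.5 equiv), 2 (1.3 equiv), CH2Cl2, −40 °C to 0 °C; then cold 1 M HCl
Reagents that add atoms: none
Why: Friedel–Crafts acylation delivered through the titanium phenolate: C8 is the only unsubstituted carbon of ring B, ortho to the C7 hydroxyl and para to the C5 hydroxyl, so it is the sole site for C-acylation, while ring A has no free carbon and any enol ester formed there is cleaved on aqueous work-up.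

Compound list
1 | phloroglucinol | Oc1cc(O)cc(O)c1 | starting material
2 | isobutyryl chloride | CC(C)C(Cl)=O | starting material
3 | 2-methyl-1-(2,4,6-trihydroxyphenyl)propan-1-one | CC(C)C(=O)c1c(O)cc(O)cc1O | intermediate
4 | 2-methyl-1-(2,4,6-trihydroxy-3-methylphenyl)propan-1-one | CC(C)C(=O)c1c(O)cc(O)c(C)c1O | intermediate (not isolated)
5 | isobutyrylfilicinic acid, 3,5-dihydroxy-6,6-dimethyl-2-(2-methylpropanoyl)cyclohexa-2,4-dien-1-one | CC(C)C(=O)C1=C(O)C=C(O)C(C)(C)C1=O | intermediate
6 | 2,4,6-trihydroxybenzaldehyde | O=Cc1c(O)cc(O)cc1O | starting material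
7 | 3-chloro-3-methylbut-1-yne | CC(C)(Cl)C#C | starting material
8 | 2,6-dihydroxy-4-[(2-methylbut-3-yn-2-yl)oxy]benzaldehyde | O=Cc1c(O)cc(OC(C)(C)C#C)cc1O | intermediate
9 | 2,6-bis[(tert-butyldimethylsilyl)oxy]-4-[(2-methylbut-3-yn-2-yl)oxy]benzaldehyde | O=Cc1c(O[Si](C)(C)C(C)(C)C)cc(OC(C)(C)C#C)cc1O[Si](C)(C)C(C)(C)C | intermediate
10 | 4-{2,6-bis[(tert-butyldimethylsilyl)oxy]-4-[(2-methylbut-3-yn-2-yl)oxy]benzylidene}-5-hydroxy-2,2-dimethyl-6-(2-methylpropanoyl)cyclohex-5-ene-1,3-dione (alkene geometry not defined) | CC(C)C(=O)C1=C(O)C(=Cc2c(O[Si](C)(C)C(C)(C)C)cc(OC(C)(C)C#C)cc2O[Si](C)(C)C(C)(C)C)C(=O)C(C)(C)C1=O | intermediate (not isolated)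
11 | 4-{2,6-bis[(tert-butyldimethylsilyl)oxy]-4-[(2-methylbut-3-yn-2-yl)oxy]benzyl}-3,5-dihydroxy-6,6-dimethyl-2-(2-methylpropanoyl)cyclohexa-2,4-dien-1-one | CC(C)C(=O)C1=C(O)C(Cc2c(O[Si](C)(C)C(C)(C)C)cc(OC(C)(C)C#C)cc2O[Si](C)(C)C(C)(C)C)=C(O)C(C)(C)C1=O | intermediate (key-step precursor)
12 | 4-({2,6-bis[(tert-butyldimethylsilyl)oxy]-3-(3-methylbuta-1,2-dien-1-yl)-4-oxocyclohexa-1,5-dien-1-yl}methyl)-3,5-dihydroxy-6,6-dimethyl-2-(2-methylpropanoyl)cyclohexa-2,4-dien-1-one (racemic at the allene-bearing ring carbon) | CC(C)C(=O)C1=C(O)C(CC2=C(O[Si](C)(C)C(C)(C)C)C(C=C=C(C)C)C(=O)C=C2O[Si](C)(C)C(C)(C)C)=C(O)C(C)(C)C1=O | intermediate (not isolated)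
13 | 4-{2,6-bis[(tert-butyldimethylsilyl)oxy]-4-hydroxy-3-(3-methylbuta-1,2-dien-1-yl)benzyl}-3,5-dihydroxy-6,6-dimethyl-2-(2-methylpropanoyl)cyclohexa-2,4-dien-1-one | CC(C)C(=O)C1=C(O)C(Cc2c(O[Si](C)(C)C(C)(C)C)cc(O)c(C=C=C(C)C)c2O[Si](C)(C)C(C)(C)C)=C(O)C(C)(C)C1=O | intermediate (not isolated)
14 | 4-({2,6-bis[(tert-butyldimethylsilyl)oxy]-3-(3-methylbut-2-en-1-ylidene)-4-oxocyclohexa-1,5-dien-1-yl}methyl)-3,5-dihydroxy-6,6-dimethyl-2-(2-methylpropanoyl)cyclohexa-2,4-dien-1-one (dienyl chain cis to the ring carbonyl) | CC(C)C(=O)C1=C(O)C(CC2=C(O[Si](C)(C)C(C)(C)C)/C(=C/C=C(C)C)C(=O)C=C2O[Si](C)(C)C(C)(C)C)=C(O)C(C)(C)C1=O | intermediate (not isolated)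
15 | 4-({5,7-bis[(tert-butyldimethylsilyl)oxy]-2,2-dimethyl-2H-chromen-6-yl}methyl)-3,5-dihydroxy-6,6-dimethyl-2-(2-methylpropanoyl)cyclohexa-2,4-dien-1-one | CC(C)C(=O)C1=C(O)C(Cc2c(O[Si](C)(C)C(C)(C)C)c3C=CC(C)(C)Oc3cc2O[Si](C)(C)C(C)(C)C)=C(O)C(C)(C)C1=O | intermediate (key-step product)
16 | 4-[(5,7-dihydroxy-2,2-dimethyl-2H-chromen-6-yl)methyl]-3,5-dihydroxy-6,6-dimethyl-2-(2-methylpropanoyl)cyclohexa-2,4-dien-1-one | CC(C)C(=O)C1=C(O)C(Cc2c(O)c3C=CC(C)(C)Oc3cc2O)=C(O)C(C)(C)C1=O | intermediate
17 | uliginosin B, 4-{[5,7-dihydroxy-2,2-dimethyl-8-(2-methylpropanoyl)-2H-chromen-6-yl]methyl}-3,5-dihydroxy-6,6-dimethyl-2-(2-methylpropanoyl)cyclohexa-2,4-dien-1-one | CC(C)C(=O)C1=C(O)C(Cc2c(O)c3c(c(C(=O)C(C)C)c2O)OC(C)(C)C=C3)=C(O)C(C)(C)C1=O | target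

Total step count: 8. Longest linear sequence: 6 steps (6 → 8 → 9 → 11 → 15 → 16 → 17; the branch 1 → 3 → 5 joins at step 5 and is equally long).

Steps most likely to fail

Step 6. At 140 °C the acidic enol of ring A may cleave the tertiary propargylic ether or a silyl ether faster than the [3,3] shift proceeds, or the bridge may fragment thermally. The fallback moves the pericyclic cascade ahead of the coupling, so that it runs on a substrate without ring A. It sets out from aldehyde 9, which is heated alone in degassed o-xylene at 140 °C. The same sequence through allenyl dienone F1, allenyl phenol F2 and quinone methide F3 should give chromene aldehyde F4; 9 has the same mirror symmetry and the same single free hydroxyl after the shift, so only one chromene can form. F4 is then coupled with 5 under the conditions of step 5 (L-proline, Hantzsch ester, CH2Cl2, rt), through Knoevenagel adduct F5. The chromene double bond is not an acceptor for the Hantzsch ester, and the reductive coupling rejoins the route at compound 15.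

Step 8. TiCl4 may ionise the bridge and scramble the two halves, the acylium ion or liberated HCl may attack the electron-rich C3=C4 double bond, or acylation may stop at oxygen. The fallback replaces the acylium electrophile by a protonated nitrile, which is too weak to attack the double bond or to acylate oxygen lastingly, and replaces TiCl4 by a much weaker Lewis acid. It sets out from 16, which is treated with isobutyronitrile (CC(C)C#N), ZnCl2 and dry HCl in Et2O at 0 °C (Houben–Hoesch reaction, the classical acylation of phloroglucinols). C8 is again the only free ring carbon, so the product should be ketiminium chloride F6, which is hydrolysed in warm aqueous methanol and rejoins the route at compound 17.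

Step 5. The formyl group of 9 is flanked by two bulky silyloxy groups, so iminium formation and condensation may be slow, and long exposure to the amine and the acidic triketone may strip a silyl group. The fallback couples before protecting. It sets out from aldehyde 8, which is combined with 5, L-proline and the Hantzsch ester in CH2Cl2. The free ortho hydroxyls assist the condensation, and Knoevenagel adduct F7 is reduced in the flask to bisphenol F8. F8 is then silylated with TBSCl and imidazole in DMF; the two phenols of ring B are silylated, whereas the vinylogous-acid enols of ring A do not retain silicon through aqueous work-up. This rejoins the route at compound 11.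

Further compounds
F1 | step 6 | 2,6-bis[(tert-butyldimethylsilyl)oxy]-3-(3-methylbuta-1,2-dien-1-yl)-4-oxocyclohexa-1,5-diene-1-carbaldehyde (allenyl dienone, racemic) | O=CC1=C(O[Si](C)(C)C(C)(C)C)C(C=C=C(C)C)C(=O)C=C1O[Si](C)(C)C(C)(C)C
F2 | step 6 | 2,6-bis[(tert-butyldimethylsilyl)oxy]-4-hydroxy-3-(3-methylbuta-1,2-dien-1-yl)benzaldehyde (allenyl phenol) | O=Cc1c(O[Si](C)(C)C(C)(C)C)cc(O)c(C=C=C(C)C)c1O[Si](C)(C)C(C)(C)C
F3 | step 6 | 2,6-bis[(tert-butyldimethylsilyl)oxy]-3-(3-methylbut-2-en-1-ylidene)-4-oxocyclohexa-1,5-diene-1-carbaldehyde (quinone methide, dienyl chain cis to the ring carbonyl) | O=CC1=C(O[Si](C)(C)C(C)(C)C)/C(=C/C=C(C)C)C(=O)C=C1O[Si](C)(C)C(C)(C)C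
F4 | step 6 | 5,7-bis[(tert-butyldimethylsilyl)oxy]-2,2-dimethyl-2H-chromene-6-carbaldehyde (chromene aldehyde) | O=Cc1c(O[Si](C)(C)C(C)(C)C)cc2OC(C)(C)C=Cc2c1O[Si](C)(C)C(C)(C)C
F5 | step 6 | 4-({5,7-bis[(tert-butyldimethylsilyl)oxy]-2,2-dimethyl-2H-chromen-6-yl}methylidene)-5-hydroxy-2,2-dimethyl-6-(2-methylpropanoyl)cyclohex-5-ene-1,3-dione (Knoevenagel adduct, alkene geometry not defined) | CC(C)C(=O)C1=C(O)C(=Cc2c(O[Si](C)(C)C(C)(C)C)cc3OC(C)(C)C=Cc3c2O[Si](C)(C)C(C)(C)C)C(=O)C(C)(C)C1=O
F6 | step 8 | ketiminium chloride of uliginosin B at the ring B acyl carbon (C8 bears C(=NH2+)CH(CH3)2, chloride counter-ion) | CC(C)C(=O)C1=C(O)C(Cc2c(O)c3c(c(C(=[NH2+])C(C)C)c2O)OC(C)(C)C=C3)=C(O)C(C)(C)C1=O.[Cl-]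
F7 | step 5 | 4-{2,6-dihydroxy-4-[(2-methylbut-3-yn-2-yl)oxy]benzylidene}-5-hydroxy-2,2-dimethyl-6-(2-methylpropanoyl)cyclohex-5-ene-1,3-dione (Knoevenagel adduct, alkene geometry not defined) | CC(C)C(=O)C1=C(O)C(=Cc2c(O)cc(OC(C)(C)C#C)cc2O)C(=O)C(C)(C)C1=O
F8 | step 5 | 4-{2,6-dihydroxy-4-[(2-methylbut-3-yn-2-yl)oxy]benzyl}-3,5-dihydroxy-6,6-dimethyl-2-(2-methylpropanoyl)cyclohexa-2,4-dien-1-one (bisphenol) | CC(C)C(=O)C1=C(O)C(Cc2c(O)cc(OC(C)(C)C#C)cc2O)=C(O)C(C)(C)C1=O
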